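**Retrosynthetic overview**
1. The last skeletal bond is the pyrone-side C(Me)=CH. It comes from a vinylogous aldol addition of the lithium dienolate of 2-ethyl-6-methoxy-3,5-dimethyl-4-pyrone (fragment B) to the core dienal (fragment A), followed by E1cB loss of the carbinol oxygen. Desilylation, C4 acetylation and acetonide removal finish the synthesis.
2. The fragment A dienal comes from the cyclohexane carbaldehyde by a Wittig and then an HWE olefination.
3. C2-Me and C3-OH come from an OH-directed epoxidation of a cyclohexene and a trans-diaxial methyl cuprate opening. The carbocycle is closed by ring-closing metathesis (C2=C3).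
4. In the acyclic diene, C1/C6 come from a Sharpless epoxidation and vinyl-copper opening. C4/C5 come from a Sharpless desymmetrisation of 2,4-dimethylpenta-1,4-dien-3-ol.
5. Ring order: the pyrone ring is built separately (Claisen-type acylation, lactonisation, O-methylation). The carbocycle forms at step 12, and the two rings are joined at step 26.

Convention: the ring carbons are C1 (side chain), C2 (Me), C3 (Me, OH), C4 (OAc), C5 (Me, OH) and C6 (OH), and C1' is the carbon on C1. The target is 1R,2S,3R,4R,5S,6S. β is the face carrying the four oxygens and α the face carrying the four carbon substituents. "Core" means the 2α,3α,5α-trimethyl-3β,4β-bis(triethylsilyloxy)-5β,6β-(isopropylidenedioxy)cyclohex-1α-yl group.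

**Fragment A**

Step 1
Reactants: 1 methacrolein; 2 isopropenylmagnesium bromide
Product: 3 2,4-dimethylpenta-1,4-dien-3-ol
Conditions: THF, 0 °C
Reagents that add atoms: none
Why: Grignard 1,2-addition to the enal gives the prochiral bis-allylic alcohol that holds C3–C6 and both ring methyls.

Step 2
Reactants: 3 2,4-dimethylpenta-1,4-dien-3-ol
Product: 4 (1R)-2-methyl-1-[(2S)-2-methyloxiran-2-yl]prop-2-en-1-ol
Conditions: Ti(OiPr)4 (10 mol %), D-(−)-diisopropyl tartrate (13 mol %), t-BuOOH, 4 Å molecular sieves, CH2Cl2, −20 °C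
Reagents that add atoms: tert-butyl hydroperoxide, CC(C)(C)OO
Why: This Sharpless asymmetric epoxidation acts as a group- and face-selective desymmetrisation, in which the D-tartrate catalyst gives the erythro epoxy alcohol (C4 R, C5 S, the later cis C4-O/C5-O pair) and the minor enantiomer is removed by a fast second epoxidation.

Step 3
Reactants: 4 epoxy alcohol
Product: 5 (2S)-2-{(1R)-1-[(4-methoxybenzyl)oxy]-2-methylprop-2-en-1-yl}-2-methyloxirane
Conditions: NaH, 4-methoxybenzyl chloride, Bu4NI (cat.), THF–DMF, 0 °C to rt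
Reagents that add atoms: 4-methoxybenzyl chloride, COc1ccc(CCl)cc1
Why: Williamson etherification proceeds cleanly because a Payne shift would need attack at the fully substituted epoxide carbon, so no stereocentre is touched.

Step 4
Reactants: 5 PMB epoxide
Product: 6 (2S,3R)-3-[(4-methoxybenzyl)oxy]-2,4-dimethylpent-4-ene-1,2-diol
Conditions: KOH, DMSO–H2O (4:1), 80 °C
Reagents that add atoms: water, O
Why: SN2 epoxide hydrolysis under basic conditions attacks only the CH2 terminus (C6), so the C5–O bond and its configuration are kept.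

Step 5
Reactants: 6 diol
Product: 8 ethyl (2E,4S,5R)-4-hydroxy-5-[(4-methoxybenzyl)oxy]-4,6-dimethylhepta-2,6-dienoate, via hydroxy aldehyde 7 (not isolated)
Conditions: (COCl)2, DMSO, Et3N, CH2Cl2, −78 °C; then Ph3P=CHCO2Et, −78 °C to rt
Reagents that add atoms: ethyl (triphenylphosphoranylidene)acetate, CCOC(=O)C=P(c1ccccc1)(c1ccccc1)c1ccccc1
Why: A Swern oxidation and Wittig olefination in one flask oxidises only the primary alcohol without glycol cleavage, and the stabilised ylide gives the E-enoate from the non-enolisable aldehyde.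

Step 6
Reactants: 8 hydroxy enoate
Product: 9 ethyl (2E,4S,5R)-5-[(4-methoxybenzyl)oxy]-4,6-dimethyl-4-(triethylsilyloxy)hepta-2,6-dienoate
Conditions: Et3SiOTf, 2,6-lutidine, CH2Cl2, −78 to 0 °C
Reagents that add atoms: triethylsilyl triflate, CC[Si](CC)(CC)OS(=O)(=O)C(F)(F)F
Why: Silyl triflate silylation caps the tertiary C5-OH, so only one hydroxyl binds titanium in step 8.

Step 7
Reactants: 9 TES enoate
Product: 10 (2E,4S,5R)-5-[(4-methoxybenzyl)oxy]-4,6-dimethyl-4-(triethylsilyloxy)hepta-2,6-dien-1-ol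
Conditions: i-Bu2AlH (2.5 equiv), CH2Cl2, −78 °C
Reagents that add atoms: none
Why: 1,2-Reduction of the enoate with the aluminium hydride gives the E-allylic alcohol without touching the ethers.

Step 8
Reactants: 10 allylic alcohol
Product: 11 {(2R,3S)-3-[(2R,3R)-3-[(4-methoxybenzyl)oxy]-4-methyl-2-(triethylsilyloxy)pent-4-en-2-yl]oxiran-2-yl}methanol
Conditions: Ti(OiPr)4, D-(−)-diethyl tartrate, t-BuOOH, 4 Å molecular sieves, CH2Cl2, −20 °C
Reagents that add atoms: tert-butyl hydroperoxide, CC(C)(C)OO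
Why: Reagent-controlled Sharpless asymmetric epoxidation of the E-allylic alcohol gives the trans epoxide that fixes C6 (final configuration) and C1 (to be inverted), while the isopropenyl group is inert because it is not an allylic alcohol.

Step 9
Reactants: 11 epoxy alcohol
Product: 12 (2S,3S,4S,5R)-2-ethenyl-5-[(4-methoxybenzyl)oxy]-4,6-dimethyl-4-(triethylsilyloxy)hept-6-ene-1,3-diol
Conditions: CH2=CHMgBr (5 equiv), CuI (0.3 equiv), THF, −30 to 0 °C
Reagents that add atoms: vinylmagnesium bromide, C=C[Mg]Br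
Why: Copper-catalysed SN2 opening of the 2,3-epoxy alcohol occurs at C1, because C6 is neopentyl-blocked, and the inversion sets the C1/C6 relationship that becomes trans on the ring.

Step 10
Reactants: 12 1,3-diol
Product: 13 (2S,3S,4S,5R)-2-ethenyl-3-hydroxy-5-[(4-methoxybenzyl)oxy]-4,6-dimethyl-4-(triethylsilyloxy)hept-6-en-1-yl pivalate
Conditions: pivaloyl chloride (1.1 equiv), pyridine, CH2Cl2, 0 °C
Reagents that add atoms: pivaloyl chloride, CC(C)(C)C(=O)Cl
Why: Sterically selective acylation esterifies the primary C1'-OH and leaves the hindered secondary C6-OH free.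

Step 11
Reactants: 13 pivalate
Product: 15 (2S)-2-[(4S,5S)-5-{(1R)-1-[(4-methoxybenzyl)oxy]-2-methylprop-2-en-1-yl}-2,2,5-trimethyl-1,3-dioxolan-4-yl]but-3-en-1-yl pivalate, via diol 14 (not isolated)
Conditions: camphorsulfonic acid (10 mol %), MeOH, 0 °C to rt; evaporate; 2,2-dimethoxypropane, CH2Cl2, rt
Reagents that add atoms: 2,2-dimethoxypropane, COC(C)(C)OC
Why: Acid-catalysed desilylation and ketalisation can give only one acetonide, because C5-OH and C6-OH are the only free hydroxyls, and this differentiates C6-O from C4-O to the end.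

Step 12
Reactants: 15 acyclic diene
Product: 16 cyclohexene PMB ether: 1α-(pivaloyloxymethyl)-3,5α-dimethyl-4β-(4-methoxybenzyloxy)-5β,6β-(isopropylidenedioxy)cyclohex-2-ene
Conditions: second-generation Grubbs catalyst (H2IMes)(PCy3)Cl2Ru=CHPh (5 mol %), CH2Cl2 (2 mM), 40 °C
Reagents that add atoms: none
Why: Ring-closing metathesis of the vinyl and isopropenyl groups, held cis on the dioxolane, forms the trisubstituted six-membered C2=C3 alkene without touching a stereocentre.

Step 13
Reactants: 16 cyclohexene PMB ether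
Product: 17 cyclohexenol: 16 with a free 4β-OH
Conditions: DDQ (1.3 equiv), CH2Cl2–pH 7 buffer, 0 °C
Reagents that add atoms: none
Why: Oxidative PMB cleavage frees only the allylic C4-OH, and the acetonide, pivalate and alkene survive.

Step 14
Reactants: 17 cyclohexenol
Product: 18 2β,3β-epoxide of 17
Conditions: mCPBA, CH2Cl2, 0 °C
Reagents that add atoms: 3-chloroperoxybenzoic acid, OOC(=O)c1cccc(Cl)c1
Why: Henbest hydroxyl-directed epoxidation delivers the oxygen from the β face through hydrogen bonding to the pseudo-equatorial C4-OH, and the α face at C2 is screened by the C1 arm, which sets C3.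

Step 15
Reactants: 18 epoxy alcohol
Product: 19 diol: 1α-(pivaloyloxymethyl)-2α,3α,5α-trimethyl-5β,6β-(isopropylidenedioxy)cyclohexane-3β,4β-diol
Conditions: MeLi (10 equiv), CuI (5 equiv), Et2O, −20 °C to rt
Reagents that add atoms: methyllithium (used as Me2CuLi), C[Li]
Why: Gilman cuprate opening follows the Fürst–Plattner rule, so methyl attacks the less substituted C2 from the α face with inversion to give axial 2α-Me and axial 3β-OH, and the cis epoxy alkoxide cannot undergo a Payne shift.

Step 16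
Reactants: 19 diol
Product: 20 3β,4β-bis(triethylsilyl) ether of 19 (core-CH2OPiv)
Conditions: Et3SiOTf (4 equiv), 2,6-lutidine, CH2Cl2, 0 °C to rt
Reagents that add atoms: triethylsilyl triflate, CC[Si](CC)(CC)OS(=O)(=O)C(F)(F)F
Why: Exhaustive silylation with the triflate masks both hydroxyls with fluoride-labile groups that are orthogonal to the acetonide.

Step 17
Reactants: 20 pivalate
Product: 21 core-CH2OH
Conditions: i-Bu2AlH (2.5 equiv), CH2Cl2, −78 °C
Reagents that add atoms: none
Why: Reductive ester cleavage removes the only ester, and the silyl ethers and ketal are inert to the hydride.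

Step 18
Reactants: 21 primary alcohol
Product: 22 core-CHO (equatorial 1α-carbaldehyde)
Conditions: Dess–Martin periodinane, CH2Cl2, rt
Reagents that add atoms: none
Why: Dess–Martin oxidation is neutral enough not to epimerise C1, which is in any case the favoured equatorial epimer.

Step 19
Reactants: 22 core aldehyde
Product: 23 (2E)-2-methyl-3-(core)prop-2-enal
Conditions: Ph3P=C(Me)CHO, toluene, 100 °C
Reagents that add atoms: 2-(triphenylphosphoranylidene)propanal, CC(C=O)=P(c1ccccc1)(c1ccccc1)c1ccccc1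
Why: Wittig olefination with the stabilised, non-basic ylide gives the E-trisubstituted enal without β-elimination or C1 epimerisation.

Step 20
Reactants: 23 enal
Product: 24 ethyl (2E,4E)-4-methyl-5-(core)penta-2,4-dienoate
Conditions: (EtO)2P(O)CH2CO2Et, NaH, THF, 0 °C to rt
Reagents that add atoms: triethyl phosphonoacetate, CCOC(=O)CP(=O)(OCC)OCC
Why: Horner–Wadsworth–Emmons olefination of an enal gives the E-disubstituted alkene with high selectivity.

Step 21
Reactants: 24 dienoate
Product: 25 (2E,4E)-4-methyl-5-(core)penta-2,4-dien-1-ol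
Conditions: i-Bu2AlH (2.5 equiv), CH2Cl2, −78 °C
Reagents that add atoms: none
Why: 1,2-Reduction of the dienoate with the aluminium hydride stops cleanly at the dienol.

Step 22
Reactants: 25 dienol
Product: 26 (2E,4E)-4-methyl-5-(core)penta-2,4-dienal (fragment A)
Conditions: MnO2, CH2Cl2, rt
Reagents that add atoms: none
Why: Chemoselective MnO2 oxidation of the allylic alcohol gives the dienal without alkene isomerisation.

**Fragment B**

Step 23
Reactants: 27 methyl 2-methyl-3-oxopentanoate; 28 N-methoxy-N-methylpropanamide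
Product: 30 methyl 2,4-dimethyl-3,5-dioxoheptanoate, via sodium lithium dianion 29 (not isolated)
Conditions: NaH, THF, 0 °C; n-BuLi, 0 °C; then 28, 0 °C to rt
Reagents that add atoms: none
Why: Claisen-type acylation of the β-keto ester dianion occurs at its more reactive γ-carbon, and the Weinreb amide chelate prevents over-addition and proton exchange.

Step 24
Reactants: 30 triketide ester
Product: 31 6-ethyl-4-hydroxy-3,5-dimethyl-2H-pyran-2-one
Conditions: DBU, toluene, 110 °C
Reagents that add atoms: none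
Why: Base-mediated enol lactonisation of the 3,5-dioxo ester closes the pyrone ring with loss of methanol.

Step 25
Reactants: 31 hydroxy-α-pyrone
Product: 32 2-ethyl-6-methoxy-3,5-dimethyl-4H-pyran-4-one (fragment B)
Conditions: MeOTf, CH2Cl2, rt
Reagents that add atoms: methyl triflate, COS(=O)(=O)C(F)(F)F
Why: O-Methylation with the hard electrophile occurs at the lactone carbonyl oxygen, giving a hydroxypyrylium ion that loses a proton to the α-methoxy-γ-pyrone.

**Union and endgame (light excluded)**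

Step 26
Reactants: 32 fragment B; 26 fragment A
Product: 34 2-[(4E,6E)-3-hydroxy-6-methyl-7-(core)hepta-4,6-dien-2-yl]-6-methoxy-3,5-dimethyl-4H-pyran-4-one (epimer mixture at the two new centres), via lithium dienolate 33 (not isolated)
Conditions: 32 (1.5 equiv), LiN(SiMe3)2 (1.45 equiv), THF, −78 °C; then 26, −78 °C
Reagents that add atoms: none
Why: In this intermolecular vinylogous aldol addition the base removes the only vinylogously acidic proton (the ethyl CH2), the extended enolate adds 1,2 to the dienal, and the two new centres are erased in step 27.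

Step 27
Reactants: 34 aldol adduct
Product: 36 2-[(2E,4E,6E)-6-methyl-7-(core)hepta-2,4,6-trien-2-yl]-6-methoxy-3,5-dimethyl-4H-pyran-4-one, via allylic acetate 35 (not isolated)
Conditions: Ac2O, Et3N, DMAP (cat.), CH2Cl2, 0 °C; then DBU, rt
Reagents that add atoms: acetic anhydride, CC(=O)OC(C)=O (its acetyl is carried only by 35)
Why: Acetylation followed by E1cB elimination through the pyrone-stabilised carbanion gives the favoured E alkene with the pyrone and the chain trans.

Step 28
Reactants: 36 protected triene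
Product: 37 3β,4β-diol of the triene pyrone (acetonide retained)
Conditions: HF·pyridine, pyridine, THF, 0 °C to rt
Reagents that add atoms: none
Why: Buffered fluoride desilylation removes both TES groups and leaves the ketal, the polyene and the methoxypyrone untouched.

Step 29
Reactants: 37 diol
Product: 38 4β-acetate of 37
Conditions: Ac2O, DMAP, pyridine, rt to 40 °C
Reagents that add atoms: acetic anhydride, CC(=O)OC(C)=O
Why: DMAP-catalysed acylation acetylates the only secondary hydroxyl, since C3-OH is tertiary and axial and C6-O is still in the ketal.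

Step 30
Reactants: 38 acetate acetonide
Product: 39 amaurone A
Conditions: AcOH–H2O (4:1), 45 °C, dark
Reagents that add atoms: none
Why: Mild acetal hydrolysis frees the cis C5/C6 diol without breaking a C–O bond at a stereocentre, and acyl migration to the tertiary neighbours is thermodynamically uphill.

**Compound list**
1 | methacrolein | C=C(C)C=O | starting material
2 | isopropenylmagnesium bromide | C=C(C)[Mg]Br | starting material
3 | 2,4-dimethylpenta-1,4-dien-3-ol | C=C(C)C(O)C(C)=C | intermediate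
4 | (1R)-2-methyl-1-[(2S)-2-methyloxiran-2-yl]prop-2-en-1-ol | C=C(C)[C@@H](O)[C@]1(C)CO1 | intermediate
5 | PMB ether of 4 | C=C(C)[C@@H](OCc1ccc(OC)cc1)[C@]1(C)CO1 | intermediate
6 | (2S,3R)-3-(PMB-oxy)-2,4-dimethylpent-4-ene-1,2-diol | C=C(C)[C@@H](OCc1ccc(OC)cc1)[C@@](C)(O)CO | intermediate
7 | (2R,3R)-2-hydroxy-3-(PMB-oxy)-2,4-dimethylpent-4-enal | C=C(C)[C@@H](OCc1ccc(OC)cc1)[C@@](C)(O)C=O | intermediate
8 | ethyl (2E,4S,5R)-4-hydroxy-5-(PMB-oxy)-4,6-dimethylhepta-2,6-dienoate | C=C(C)[C@@H](OCc1ccc(OC)cc1)[C@@](C)(O)/C=C/C(=O)OCC | intermediate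
9 | C5 TES ether of 8 | C=C(C)[C@@H](OCc1ccc(OC)cc1)[C@@](C)(O[Si](CC)(CC)CC)/C=C/C(=O)OCC | intermediate
10 | (2E,4S,5R)-allylic alcohol | C=C(C)[C@@H](OCc1ccc(OC)cc1)[C@@](C)(O[Si](CC)(CC)CC)/C=C/CO | intermediate
11 | (2R,3S)-trans-epoxy alcohol | C=C(C)[C@@H](OCc1ccc(OC)cc1)[C@@](C)(O[Si](CC)(CC)CC)[C@H]1O[C@@H]1CO | intermediate
12 | (2S,3S,4S,5R)-2-ethenyl 1,3-diol | C=C(C)[C@@H](OCc1ccc(OC)cc1)[C@@](C)(O[Si](CC)(CC)CC)[C@@H](O)[C@H](CO)C=C | intermediate
13 | primary pivalate of 12 | C=C(C)[C@@H](OCc1ccc(OC)cc1)[C@@](C)(O[Si](CC)(CC)CC)[C@@H](O)[C@H](COC(=O)C(C)(C)C)C=C | intermediate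
14 | C5,C6-diol (TES removed) | C=C(C)[C@@H](OCc1ccc(OC)cc1)[C@@](C)(O)[C@@H](O)[C@H](COC(=O)C(C)(C)C)C=C | intermediate
15 | C5/C6 acetonide diene | C=C(C)[C@@H](OCc1ccc(OC)cc1)[C@@]1(C)OC(C)(C)O[C@H]1[C@H](COC(=O)C(C)(C)C)C=C | intermediate
16 | cyclohexene PMB ether | CC(C)(C)C(=O)OC[C@@H]1C=C(C)[C@@H](OCc2ccc(OC)cc2)[C@@]2(C)OC(C)(C)O[C@@H]12 | intermediate
17 | cyclohexenol (4β-OH) | CC(C)(C)C(=O)OC[C@@H]1C=C(C)[C@@H](O)[C@@]2(C)OC(C)(C)O[C@@H]12 | intermediate
18 | 2β,3β-epoxy alcohol | CC(C)(C)C(=O)OC[C@@H]1[C@H]3O[C@@]3(C)[C@@H](O)[C@@]2(C)OC(C)(C)O[C@@H]12 | intermediate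
19 | 2α-methyl 3β,4β-diol | CC(C)(C)C(=O)OC[C@@H]1[C@H](C)[C@@](C)(O)[C@@H](O)[C@@]2(C)OC(C)(C)O[C@@H]12 | intermediate
20 | core-CH2OPiv | CC(C)(C)C(=O)OC[C@@H]1[C@H](C)[C@@](C)(O[Si](CC)(CC)CC)[C@@H](O[Si](CC)(CC)CC)[C@@]2(C)OC(C)(C)O[C@@H]12 | intermediate
21 | core-CH2OH | OC[C@@H]1[C@H](C)[C@@](C)(O[Si](CC)(CC)CC)[C@@H](O[Si](CC)(CC)CC)[C@@]2(C)OC(C)(C)O[C@@H]12 | intermediate
22 | core-CHO | O=C[C@@H]1[C@H](C)[C@@](C)(O[Si](CC)(CC)CC)[C@@H](O[Si](CC)(CC)CC)[C@@]2(C)OC(C)(C)O[C@@H]12 | intermediate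
23 | (2E)-2-methyl-3-(core)prop-2-enal | O=C/C(C)=C/[C@@H]1[C@H](C)[C@@](C)(O[Si](CC)(CC)CC)[C@@H](O[Si](CC)(CC)CC)[C@@]2(C)OC(C)(C)O[C@@H]12 | intermediate
24 | ethyl (2E,4E)-4-methyl-5-(core)penta-2,4-dienoate | CCOC(=O)/C=C/C(C)=C/[C@@H]1[C@H](C)[C@@](C)(O[Si](CC)(CC)CC)[C@@H](O[Si](CC)(CC)CC)[C@@]2(C)OC(C)(C)O[C@@H]12 | intermediate
25 | (2E,4E)-dienol | OC/C=C/C(C)=C/[C@@H]1[C@H](C)[C@@](C)(O[Si](CC)(CC)CC)[C@@H](O[Si](CC)(CC)CC)[C@@]2(C)OC(C)(C)O[C@@H]12 | intermediate
26 | (2E,4E)-dienal, fragment A | O=C/C=C/C(C)=C/[C@@H]1[C@H](C)[C@@](C)(O[Si](CC)(CC)CC)[C@@H](O[Si](CC)(CC)CC)[C@@]2(C)OC(C)(C)O[C@@H]12 | intermediate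
27 | methyl 2-methyl-3-oxopentanoate | CCC(=O)C(C)C(=O)OC | starting material
28 | N-methoxy-N-methylpropanamide | CCC(=O)N(C)OC | starting material
29 | sodium lithium dianion of 27 | CC=C(O[Li])C(C)=C(OC)O[Na] | intermediate
30 | methyl 2,4-dimethyl-3,5-dioxoheptanoate | CCC(=O)C(C)C(=O)C(C)C(=O)OC | intermediate
31 | 6-ethyl-4-hydroxy-3,5-dimethyl-2H-pyran-2-one | CCc1oc(=O)c(C)c(O)c1C | intermediate
32 | 2-ethyl-6-methoxy-3,5-dimethyl-4H-pyran-4-one, fragment B | CCc1oc(OC)c(C)c(=O)c1C | intermediate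
33 | lithium dienolate of 32 | CC=C1OC(OC)=C(C)C(O[Li])=C1C | intermediate
34 | vinylogous aldol adduct (epimers at the two new centres) | COc1oc(C(C)C(O)/C=C/C(C)=C/[C@@H]2[C@H](C)[C@@](C)(O[Si](CC)(CC)CC)[C@@H](O[Si](CC)(CC)CC)[C@@]3(C)OC(C)(C)O[C@@H]23)c(C)c(=O)c1C | intermediate
35 | allylic acetate of 34 | COc1oc(C(C)C(OC(C)=O)/C=C/C(C)=C/[C@@H]2[C@H](C)[C@@](C)(O[Si](CC)(CC)CC)[C@@H](O[Si](CC)(CC)CC)[C@@]3(C)OC(C)(C)O[C@@H]23)c(C)c(=O)c1C | intermediate
36 | fully protected (E,E,E)-triene pyrone | COc1oc(/C(C)=C/C=C/C(C)=C/[C@@H]2[C@H](C)[C@@](C)(O[Si](CC)(CC)CC)[C@@H](O[Si](CC)(CC)CC)[C@@]3(C)OC(C)(C)O[C@@H]23)c(C)c(=O)c1C | intermediate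
37 | 3β,4β-diol acetonide | COc1oc(/C(C)=C/C=C/C(C)=C/[C@@H]2[C@H](C)[C@@](C)(O)[C@@H](O)[C@@]3(C)OC(C)(C)O[C@@H]23)c(C)c(=O)c1C | intermediate
38 | 4β-acetate acetonide | COc1oc(/C(C)=C/C=C/C(C)=C/[C@@H]2[C@H](C)[C@@](C)(O)[C@@H](OC(C)=O)[C@@]3(C)OC(C)(C)O[C@@H]23)c(C)c(=O)c1C | intermediate
39 | amaurone A | COc1oc(/C(C)=C/C=C/C(C)=C/[C@@H]2[C@H](C)[C@@](C)(O)[C@@H](OC(C)=O)[C@@](C)(O)[C@H]2O)c(C)c(=O)c1C | target

**Count and risks**
Total steps: 30. Longest linear sequence: 27 (steps 1–22, then 26–30).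

Step 15 (methyl cuprate on the trisubstituted epoxide). The epoxide is hindered, so the cuprate may react slowly or cause rearrangement to a ketone. The fallback sets out from 18 and brings the methyl group in as a masked carbanion. Lithiated methyl phenyl sulfone (PhSO2CH3, n-BuLi, THF–DMPU, rt to 50 °C) opens 18 in the same trans-diaxial sense at C2. This gives the 2α-(phenylsulfonylmethyl) 3β,4β-diol F1. Reductive desulfonylation with Na(Hg) and Na2HPO4 in MeOH turns the CH2SO2Ph group into CH3, and the route is rejoined at 19.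

Step 26 (vinylogous aldol union). Proton transfer to the dienolate, conjugate addition or retro-aldol on work-up could lower the yield. The fallback sets out from 32 and 26 and replaces addition–elimination by an olefination. The lithium dienolate 33 is quenched with N-bromosuccinimide to give 2-(1-bromoethyl)-6-methoxy-3,5-dimethyl-4H-pyran-4-one F2. An Arbuzov reaction with P(OEt)3 at 120 °C gives diethyl [1-(6-methoxy-3,5-dimethyl-4-oxo-4H-pyran-2-yl)ethyl]phosphonate F3. Deprotonation with LiN(SiMe3)2 and addition of 26 (Horner–Wadsworth–Emmons) gives the triene directly, and the route is rejoined at 36.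

Step 30 (acid removal of the hindered acetonide next to the acetate). Cleavage may be incomplete, the acetyl group may be lost, or it may migrate. The fallback sets out from 36 and reorders the endgame so that the last step uses fluoride. Treatment with 1 M HCl in THF strips both silyl ethers and the ketal before any acetate is present, giving the deacetyl tetraol F4. Et3SiCl and imidazole in DMF at −20 °C cap the less hindered secondary C6-OH to give the 6-O-triethylsilyl triol F5. Ac2O and DMAP then acetylate the remaining secondary C4-OH to give the 4-O-acetyl 6-O-triethylsilyl ether F6. HF·pyridine finally returns to the route at 39.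

**Further compounds**
F1 | step 15 | 2α-(phenylsulfonylmethyl) 3β,4β-diol | CC(C)(C)C(=O)OC[C@@H]1[C@H](CS(=O)(=O)c3ccccc3)[C@@](C)(O)[C@@H](O)[C@@]2(C)OC(C)(C)O[C@@H]12
F2 | step 26 | 2-(1-bromoethyl)-6-methoxy-3,5-dimethyl-4H-pyran-4-one | CC(Br)c1oc(OC)c(C)c(=O)c1C
F3 | step 26 | diethyl [1-(6-methoxy-3,5-dimethyl-4-oxo-4H-pyran-2-yl)ethyl]phosphonate | CCOP(=O)(OCC)C(C)c1oc(OC)c(C)c(=O)c1C
F4 | step 30 | deacetyl tetraol | COc1oc(/C(C)=C/C=C/C(C)=C/[C@@H]2[C@H](C)[C@@](C)(O)[C@@H](O)[C@@](C)(O)[C@H]2O)c(C)c(=O)c1C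
F5 | step 30 | 6-O-triethylsilyl triol | COc1oc(/C(C)=C/C=C/C(C)=C/[C@@H]2[C@H](C)[C@@](C)(O)[C@@H](O)[C@@](C)(O)[C@H]2O[Si](CC)(CC)CC)c(C)c(=O)c1C
F6 | step 30 | 4-O-acetyl 6-O-triethylsilyl ether | COc1oc(/C(C)=C/C=C/C(C)=C/[C@@H]2[C@H](C)[C@@](C)(O)[C@@H](OC(C)=O)[C@@](C)(O)[C@H]2O[Si](CC)(CC)CC)c(C)c(=O)c1C
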